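## Analysis of the target

Target 22 is a coumarin in which ring A is the benzene ring C4a–C5–C6–C7–C8–C8a, ring B is the lactone ring O1–C2–C3–C4–C4a–C8a, and ring C is a 2,3-dihydro-4H-pyran-4-one bonded through its C6' to C3. Ring A is hexasubstituted: C5 carries the 3-hydroxybutan-2-yl group (C2'' benzylic, C3'' carbinol), C6 and C8 carry methyl groups, C7 a free phenol, C8a the lactone oxygen and C4a the C4–H carbon. C5 is meta to both ring oxygens (on C7 and C8a) and lies between C6–CH3 and C4a, so electrophilic substitution of an oxygenated arene cannot reach it; this feature, ring A with its stereodefined branch at C5, is what the strategy is built on. Of the three stereocentres, C2'' (R) and C3'' (R) are contiguous, with the aryl and hydroxyl groups anti along the zig-zag butane chain, the relationship that results when a trans-2,3-disubstituted epoxide is opened with inversion at one carbon. C2' (S) in ring C lies seven bonds from C2'' and cannot be controlled from the side chain, so two independent sources of chirality are needed. Ring C is a vinylogous ester and a β-alkoxy ketone: base can open it by retro-oxa-Michael reaction, which would scramble C2', and amines can exchange at C6'. The lactone is base-labile, and the C3''–OH sits peri to C4, where it can add to C3=C4 or, in any aldehyde precursor, close to a lactol. The difficulty is therefore the fully substituted ring A with its branch at the least accessible carbon, together with the mildness required once ring C is in place.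

## Retrosynthetic reasoning

**22 to 21.** The last bond cut is the O–Si bond at C3''. A silyl ether keeps the side-chain oxygen from closing onto C4 or onto a formyl group earlier in the route. Its removal with acidic fluoride should leave the lactone and the vinylogous ester of ring C untouched.

**21 to 12 and 19.** Ring B is cut at C3=C4 and O1–C2. This is the most reliable coumarin closure and is deliberately kept conventional. Salicylaldehyde 12 supplies C4, ring A and the side chain; ester 19 supplies C2, C3 and the complete ring C. In 19 the second ketone of the polyketide chain is already tied up as the vinylogous ester, so the acetate CH2 is the only doubly activated position and the condensation can take one course only.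

**12 to 6 and 10 (key disconnection).** Ring A is not bought but made, cut at C5–C6 and C4a–C8a. Ynal 6 brings the formyl carbon (future C4), C4a, C5 and the intact C2''/C3'' diad. Diene 10 brings C6, C7, C8 and C8a with both methyl groups and both oxygens. A [4+2] cycloaddition followed by expulsion of the methoxy group makes the ring aromatic. The polarity of the partners fixes the orientation: the nucleophilic CH(CH3) terminus of 10 meets the β-carbon of 6. What is gained: no arene starting material, no halogen meta to two oxygens, no formylation and no phenol protection. The forward reaction has to join two substituted carbons and must engage the triple bond of 6, not its formyl group.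

**6 to 3, 2 and 1.** The formyl group is removed to give terminal alkyne 3, and the silyl group to give alkynol 2. The C2''–alkyne bond is cut back to epoxide 1 and a two-carbon acetylide nucleophile. Epoxide 1 is C2-symmetric, so there is no regiochemical question, and inversion at the attacked carbon gives exactly the required (R,R) diad.

**10 to 8 and 7.** The two O–Si bonds are cut in turn, back to commercial β-keto ester 7.

**19 to 17, then 14 and 16, then 13 and 15.** Ring C is opened at O1'–C6' to hydroxy diketo ester 18, which is carried as silyl ether 17. The C4'–C5' bond is then cut to dianion 16, made from 15, and ester 14, which is the silyl ether of chiral-pool hydroxy ester 13. C2' is never touched after purchase.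

## Alternatives that were turned down

**Alternative 1:** The textbook route keeps an intact benzene ring and cuts the aryl–alkyl bond C5–C2''. The forward key step is a CuI-catalysed opening of epoxide 1 by the Grignard reagent of 1-bromo-3,5-dimethoxy-2,4-dimethylbenzene (A1), giving (2R,3R)-3-(3,5-dimethoxy-2,4-dimethylphenyl)butan-2-ol (A2). Ether cleavage, silylation and ortho-formylation would then lead to 12. It was turned down for three reasons. A1 is not a commercial arene, and its bromine sits meta to both oxygens where electrophilic substitution cannot place it, so A1 alone costs several steps. An ortho-substituted aryl metal must open an internal epoxide, a slow reaction that competes with halohydrin formation and elimination. The two methyl ethers of A2 must later be cleaved by a strong Lewis acid next to a secondary alcohol, and the formyl group must still be forced into the last free position beside the branch. The path to 12 is estimated to be about twice as long.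

**Alternative 2:** A 6π route cuts ring A at C6–C7 after the two-carbon unit C8–C8a has been added. The forward key step is a thermal cascade between 4-methyl-3-{(2R,3R)-3-[(tert-butyldimethylsilyl)oxy]butan-2-yl}cyclobut-2-en-1-one (A3) and tri(propan-2-yl)(prop-1-yn-1-yloxy)silane (A4). Heating opens A3 by a 4π process to a ketene that adds to A4 in a [2+2] sense; a second 4π opening and a 6π electrocyclization follow, and tautomerization gives 5-{(2R,3R)-3-[(tert-butyldimethylsilyl)oxy]butan-2-yl}-2,6-dimethyl-3-{[tri(propan-2-yl)silyl]oxy}phenol (A5). It was turned down on step economy. A3 needs a regiocontrolled ketene [2+2] addition to alkyne 3 and a dehalogenation, and carries a stereocentre that is thrown away. A4 is a hydrolytically sensitive silyl ynol ether that has to be prepared as well. A5 lacks the C4 carbon, so a separate formylation at the hindered position next to the branch and a further silyl cleavage remain. The same ring would cost three to four more steps than the [4+2] route.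

**Alternative 3:** Ring C could be made last, cut at O1'–C6' and C2'–C3', with C2' set by a catalyst. The forward key step is an asymmetric hetero-Diels–Alder reaction of the coumarinyl diene 5-{(2R,3R)-3-[(tert-butyldimethylsilyl)oxy]butan-2-yl}-7-[(tert-butyldimethylsilyl)oxy]-3-{1-methoxy-3-[(trimethylsilyl)oxy]buta-1,3-dien-1-yl}-6,8-dimethyl-2H-chromen-2-one (A6) with acetaldehyde (A7), catalysed by a chiral (salen)CrCl complex of trivalent chromium, followed by acid. It was turned down because the oxygenated terminus of A6 is fully substituted and conjugated to an electron-poor coumarin, and both features lower the reactivity of such dienes. A7 offers the catalyst only a methyl group against a hydrogen atom to tell its two faces apart, so the control at C2' would rest on the smallest possible difference. A6 also has to be made from a 1,3-dicarbonyl side chain at C3 whose two carbonyl groups must be told apart, on a coumarin whose C4 is an open Michael acceptor. The route adds at least three linear steps after the convergent point, whereas C2' can simply be bought in 13.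

Key step: step 6

Remark: compounds 1, 7, 13 and 15 and all reagents are taken as commercial; the side-chain configuration read from the SMILES is (2''R,3''R), the diad obtained by inversion at one carbon of (2R,3R)-2,3-epoxybutane.

## Route

**Step 1**
Reactants: 1 (2R,3R)-2,3-dimethyloxirane
Product: 2 (2R,3R)-3-methylpent-4-yn-2-ol
Conditions: LiC≡CH·H2NCH2CH2NH2, DMSO, 0 °C to rt; then H2O
Reagents that add atoms: lithium acetylide ethylenediamine complex, [Li+].[C-]#C.NCCN
Why: SN2 opening of an epoxide by an acetylide; the two carbons of the C2-symmetric epoxide are equivalent, attack anti to the C–O bond inverts the attacked carbon and leaves the carbinol carbon untouched, so only the (2R,3R) alkynol, with the ethynyl and hydroxyl groups anti along the butane chain, should form.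

**Step 2**
Reactants: 2 (2R,3R)-3-methylpent-4-yn-2-ol
Product: 3 tert-butyl(dimethyl){[(2R,3R)-3-methylpent-4-yn-2-yl]oxy}silane
Conditions: TBSCl, imidazole, DMF, rt
Reagents that add atoms: tert-butyldimethylsilyl chloride, CC(C)(C)[Si](C)(C)Cl
Why: Standard silylation of a secondary alcohol; the ether is needed to survive n-BuLi and the silyl diene, and later to prevent lactol formation and oxa-Michael addition at C4.

**Step 3**
Reactants: 3 tert-butyl(dimethyl){[(2R,3R)-3-methylpent-4-yn-2-yl]oxy}silane
Product: 6 (4R,5R)-5-[(tert-butyldimethylsilyl)oxy]-4-methylhex-2-ynal, via lithium acetylide 4 (not isolated), via lithium hemiaminal alkoxide 5 (not isolated)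
Conditions: n-BuLi, THF, −78 °C; DMF, −78 to 0 °C; inverse quench into aq. KH2PO4/MTBE, 0 °C
Reagents that add atoms: N,N-dimethylformamide, CN(C)C=O
Why: Formylation of a lithium acetylide with DMF; the tetrahedral adduct 5 is stable until the buffered inverse quench, which releases the ynal while protonating the amine, so conjugate addition and propargyl–allenyl isomerization at C4 should be avoided.

**Step 4**
Reactants: 7 methyl 2-methyl-3-oxopentanoate
Product: 8 methyl 2-methyl-3-[(trimethylsilyl)oxy]pent-2-enoate
Conditions: TMSCl, Et3N, CH2Cl2, rt
Reagents that add atoms: trimethylsilyl chloride, C[Si](C)(C)Cl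
Why: O-silylation of the enol of a β-keto ester (first stage of a Chan-type diene synthesis); the alkene geometry is of no consequence.

**Step 5**
Reactants: 8 methyl 2-methyl-3-[(trimethylsilyl)oxy]pent-2-enoate
Product: 10 (3Z)-1-methoxy-2-methyl-1,3-bis[(trimethylsilyl)oxy]penta-1,3-diene, via lithium dienolate 9 (not isolated)
Conditions: LiN(i-Pr)2 (commercial solution), THF, −78 °C; TMSCl, −78 °C to rt
Reagents that add atoms: trimethylsilyl chloride, C[Si](C)(C)Cl
Why: γ-Deprotonation of the vinylogous ester and O-silylation of the dienolate (Chan-type 1,3-bis(silyloxy)diene synthesis); allylic strain with the fully substituted C2 should place the C5 methyl cis to the silyloxy group (3Z), i.e. on the outside of the s-cis diene.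

**Step 6**
Reactants: 6 (4R,5R)-5-[(tert-butyldimethylsilyl)oxy]-4-methylhex-2-ynal; 10 (3Z)-1-methoxy-2-methyl-1,3-bis[(trimethylsilyl)oxy]penta-1,3-diene
Product: 12 6-{(2R,3R)-3-[(tert-butyldimethylsilyl)oxy]butan-2-yl}-2,4-dihydroxy-3,5-dimethylbenzaldehyde, via cyclohexadiene cycloadduct 11 (not isolated)
Conditions: 10 (2 equiv), toluene, −20 to 60 °C; then 0.5 M HCl, THF, 0 °C
Reagents that add atoms: none
Why: A normal-electron-demand, asynchronous [4+2] cycloaddition of the 1,1,3-trioxygenated diene 10 across the formyl-activated triple bond of 6 should give 1,4-cyclohexadiene 11; dilute acid then hydrolyses the two trimethylsilyl ethers, the mixed ketal at the future C8a collapses with loss of methanol, and the cyclohexenedione tautomerizes to the resorcinol. The closest known reaction type is the Diels–Alder benzannulation of Chan- and Brassard-type dienes with acetylenic esters, ketones and aldehydes to give resorcinol derivatives. Ring A is closed intermolecularly by the cycloaddition itself, bonds C5–C6 and C4a–C8a forming in one suprafacial event with C5–C6 leading, so no tether and no exo or endo mode is involved. The two sp3 centres created in 11 (future C6 and C8a) are erased on aromatization, so no new permanent stereocentre arises, and the C2''/C3'' diad of 6 is not epimerizable under neutral thermal conditions. The step needs regioselectivity, which the polarity of the partners should secure: the most nucleophilic diene terminus, the CH(CH3) carbon of 10, bonds to the β-carbon of the ynal and the ketene-acetal carbon to the α-carbon, so the formyl group ends ortho to the C8a hydroxyl and next to the branch. It also needs periselectivity for C≡C over C=O, which the absence of any Lewis acid and the non-polar solvent should favour, because carbonyl addition and hetero-cycloaddition of silyloxy dienes normally require Lewis acid activation. The secondary TBS ether should survive the short exposure to dilute acid.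

**Step 7**
Reactants: 13 methyl (3S)-3-hydroxybutanoate
Product: 14 methyl (3S)-3-[(tert-butyldimethylsilyl)oxy]butanoate
Conditions: TBSCl, imidazole, DMF, rt
Reagents that add atoms: tert-butyldimethylsilyl chloride, CC(C)(C)[Si](C)(C)Cl
Why: Standard silylation; it removes the acidic OH before the dianion chemistry and leaves the chiral-pool (S) centre untouched.

**Step 8**
Reactants: 15 methyl 3-oxobutanoate; 14 methyl (3S)-3-[(tert-butyldimethylsilyl)oxy]butanoate
Product: 17 methyl (7S)-7-[(tert-butyldimethylsilyl)oxy]-3,5-dioxooctanoate, via acetoacetate dianion 16 (not isolated)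
Conditions: NaH, THF, 0 °C; n-BuLi, 0 °C; then 14 (0.5 equiv), 0 °C to rt; aq. HCl
Reagents that add atoms: none
Why: Huckin–Weiler acylation, a Claisen condensation of a β-keto ester dianion at its terminal carbon; the diketo ester is deprotonated as it forms, which should prevent a second addition, and the silyloxy carbon is not part of any enolizable position.

**Step 9**
Reactants: 17 methyl (7S)-7-[(tert-butyldimethylsilyl)oxy]-3,5-dioxooctanoate
Product: 19 methyl 2-[(2S)-2-methyl-4-oxo-3,4-dihydro-2H-pyran-6-yl]acetate, via hydroxy diketo ester 18 (not isolated)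
Conditions: 48% aq. HF, MeCN, 0 °C to rt; then TsOH·H2O (cat.), CH2Cl2, 4 Å MS, rt
Reagents that add atoms: none
Why: Desilylation followed by acid-catalysed cyclodehydration of a δ-hydroxy-β-diketone; the C7 hydroxyl can reach only the C3 carbonyl in a six-membered hemiketal (6-exo-trig), dehydration gives the vinylogous ester, and the C–O bond at the stereocentre is never broken, so (S) should be retained.

**Step 10**
Reactants: 12 6-{(2R,3R)-3-[(tert-butyldimethylsilyl)oxy]butan-2-yl}-2,4-dihydroxy-3,5-dimethylbenzaldehyde; 19 methyl 2-[(2S)-2-methyl-4-oxo-3,4-dihydro-2H-pyran-6-yl]acetate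
Product: 21 5-{(2R,3R)-3-[(tert-butyldimethylsilyl)oxy]butan-2-yl}-7-hydroxy-6,8-dimethyl-3-[(2S)-2-methyl-4-oxo-3,4-dihydro-2H-pyran-6-yl]-2H-chromen-2-one, via arylidene ester 20 (not isolated)
Conditions: piperidine (0.2 equiv), AcOH (0.2 equiv), MeCN, 4 Å MS, 50 °C
Reagents that add atoms: none
Why: Knoevenagel condensation followed by lactonization (classical coumarin synthesis); the acetate CH2 of 19 is the only position activated by both the ester and the vinylogous ketone, the C8a hydroxyl closes ring B on the ester (6-exo-trig) with loss of methanol, and the buffered catalyst should keep ring C closed and C2' intact.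

**Step 11**
Reactants: 21 5-{(2R,3R)-3-[(tert-butyldimethylsilyl)oxy]butan-2-yl}-7-hydroxy-6,8-dimethyl-3-[(2S)-2-methyl-4-oxo-3,4-dihydro-2H-pyran-6-yl]-2H-chromen-2-one
Product: 22 7-hydroxy-5-[(2R,3R)-3-hydroxybutan-2-yl]-6,8-dimethyl-3-[(2S)-2-methyl-4-oxo-3,4-dihydro-2H-pyran-6-yl]-2H-chromen-2-one
Conditions: HF·pyridine, THF, 0 °C to rt
Reagents that add atoms: none
Why: Fluoride-mediated cleavage of a silyl ether under mildly acidic conditions; no base is present, so the lactone, the vinylogous ester and C2' should be unaffected and no stereocentre is touched.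

## Compound list

1 | (2R,3R)-2,3-dimethyloxirane [(2R,3R)-2,3-epoxybutane] | C[C@H]1O[C@@H]1C | starting material
2 | (2R,3R)-3-methylpent-4-yn-2-ol | C#C[C@@H](C)[C@@H](C)O | intermediate
3 | tert-butyl(dimethyl){[(2R,3R)-3-methylpent-4-yn-2-yl]oxy}silane | C#C[C@@H](C)[C@@H](C)O[Si](C)(C)C(C)(C)C | intermediate
4 | {(3R,4R)-4-[(tert-butyldimethylsilyl)oxy]-3-methylpent-1-yn-1-yl}lithium (lithium acetylide of 3, formed in the flask) | [Li]C#C[C@@H](C)[C@@H](C)O[Si](C)(C)C(C)(C)C | intermediate
5 | lithium (4R,5R)-5-[(tert-butyldimethylsilyl)oxy]-1-(dimethylamino)-4-methylhex-2-yn-1-olate (hemiaminal alkoxide, formed in the flask) | CN(C)C([O-])C#C[C@@H](C)[C@@H](C)O[Si](C)(C)C(C)(C)C.[Li+] | intermediate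
6 | (4R,5R)-5-[(tert-butyldimethylsilyl)oxy]-4-methylhex-2-ynal | O=CC#C[C@@H](C)[C@@H](C)O[Si](C)(C)C(C)(C)C | intermediate
7 | methyl 2-methyl-3-oxopentanoate (racemic) | CCC(=O)C(C)C(=O)OC | starting material
8 | methyl 2-methyl-3-[(trimethylsilyl)oxy]pent-2-enoate (either geometry) | CCC(O[Si](C)(C)C)=C(C)C(=O)OC | intermediate
9 | lithium (3Z)-1-methoxy-2-methyl-3-[(trimethylsilyl)oxy]penta-1,3-dien-1-olate (formed in the flask) | C/C=C(O[Si](C)(C)C)/C(C)=C(OC)[O-].[Li+] | intermediate
10 | (3Z)-1-methoxy-2-methyl-1,3-bis[(trimethylsilyl)oxy]penta-1,3-diene (either geometry at C1=C2) | C/C=C(O[Si](C)(C)C)/C(C)=C(OC)O[Si](C)(C)C | intermediate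
11 | 2-{(2R,3R)-3-[(tert-butyldimethylsilyl)oxy]butan-2-yl}-6-methoxy-3,5-dimethyl-4,6-bis[(trimethylsilyl)oxy]cyclohexa-1,4-diene-1-carbaldehyde (cycloadduct, mixture at the two ring sp3 carbons, formed in the flask) | COC1(O[Si](C)(C)C)C(C)=C(O[Si](C)(C)C)C(C)C([C@@H](C)[C@@H](C)O[Si](C)(C)C(C)(C)C)=C1C=O | intermediate
12 | 6-{(2R,3R)-3-[(tert-butyldimethylsilyl)oxy]butan-2-yl}-2,4-dihydroxy-3,5-dimethylbenzaldehyde | O=Cc1c(O)c(C)c(O)c(C)c1[C@@H](C)[C@@H](C)O[Si](C)(C)C(C)(C)C | intermediate
13 | methyl (3S)-3-hydroxybutanoate | C[C@H](O)CC(=O)OC | starting material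
14 | methyl (3S)-3-[(tert-butyldimethylsilyl)oxy]butanoate | C[C@H](O[Si](C)(C)C(C)(C)C)CC(=O)OC | intermediate
15 | methyl 3-oxobutanoate (methyl acetoacetate) | CC(=O)CC(=O)OC | starting material
16 | sodium lithium dianion of methyl 3-oxobutanoate (formed in the flask) | C=C([O-])C=C([O-])OC.[Na+].[Li+] | intermediate
17 | methyl (7S)-7-[(tert-butyldimethylsilyl)oxy]-3,5-dioxooctanoate | C[C@H](O[Si](C)(C)C(C)(C)C)CC(=O)CC(=O)CC(=O)OC | intermediate
18 | methyl (7S)-7-hydroxy-3,5-dioxooctanoate (formed in the flask) | C[C@H](O)CC(=O)CC(=O)CC(=O)OC | intermediate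
19 | methyl 2-[(2S)-2-methyl-4-oxo-3,4-dihydro-2H-pyran-6-yl]acetate | COC(=O)CC1=CC(=O)C[C@H](C)O1 | intermediate
20 | methyl (2Z)-3-(6-{(2R,3R)-3-[(tert-butyldimethylsilyl)oxy]butan-2-yl}-2,4-dihydroxy-3,5-dimethylphenyl)-2-[(2S)-2-methyl-4-oxo-3,4-dihydro-2H-pyran-6-yl]prop-2-enoate (formed in the flask) | COC(=O)/C(C1=CC(=O)C[C@H](C)O1)=C\c1c(O)c(C)c(O)c(C)c1[C@@H](C)[C@@H](C)O[Si](C)(C)C(C)(C)C | intermediate
21 | 5-{(2R,3R)-3-[(tert-butyldimethylsilyl)oxy]butan-2-yl}-7-hydroxy-6,8-dimethyl-3-[(2S)-2-methyl-4-oxo-3,4-dihydro-2H-pyran-6-yl]-2H-chromen-2-one | Cc1c(O)c(C)c2oc(=O)c(C3=CC(=O)C[C@H](C)O3)cc2c1[C@@H](C)[C@@H](C)O[Si](C)(C)C(C)(C)C | intermediate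
22 | 7-hydroxy-5-[(2R,3R)-3-hydroxybutan-2-yl]-6,8-dimethyl-3-[(2S)-2-methyl-4-oxo-3,4-dihydro-2H-pyran-6-yl]-2H-chromen-2-one | Cc1c(O)c(C)c2oc(=O)c(C3=CC(=O)C[C@H](C)O3)cc2c1[C@@H](C)[C@@H](C)O | target

## Step count and least certain steps

Total step count: 11. Longest linear sequence: 6 steps (steps 1, 2, 3, 6, 10 and 11; 1 to 2 to 3 to 6 to 12 to 21 to 22).

**Step 6 (key step).** Three processes are most likely to go wrong. The ketene-acetal diene may attack the formyl group, by hetero-cycloaddition or silyl-transfer aldol addition, instead of adding across the triple bond. Bond formation between the methyl-bearing diene terminus and the α-branched alkyne carbon may be slow, leaving time for hydrolytic or thermal loss of the diene. Aromatization may proceed with loss of silanol, which would retain the methyl ether at C8a. The fallback sets out from lithium acetylide 4 and returns at 12. It moves the oxidation level so that the activating group has no electrophilic carbonyl and adds no bulk. Cyanation of 4 with phenyl cyanate (THF, −78 °C to rt) would give (4R,5R)-5-[(tert-butyldimethylsilyl)oxy]-4-methylhex-2-ynenitrile F1. Cycloaddition of F1 with 10 (toluene, 80 to 110 °C) would give 2-{(2R,3R)-3-[(tert-butyldimethylsilyl)oxy]butan-2-yl}-6-methoxy-3,5-dimethyl-4,6-bis[(trimethylsilyl)oxy]cyclohexa-1,4-diene-1-carbonitrile F2. Dilute acid would aromatize F2 to 6-{(2R,3R)-3-[(tert-butyldimethylsilyl)oxy]butan-2-yl}-2,4-dihydroxy-3,5-dimethylbenzonitrile F3. Reduction of F3 with excess i-Bu2AlH (toluene, −78 to 0 °C) and acidic hydrolysis of the aldimine would give 12.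

**Step 10.** Iminium formation and C–C bond formation may be slow at an electron-rich aldehyde flanked by the hydroxyl and the silylated branch. Prolonged exposure to the amine invites retro-oxa-Michael opening of ring C, with erosion at C2', and amine exchange at C6'. The fallback sets out from 12 and returns at 22. It changes the electrophile from the silylated aldehyde to a small cyclic lactol. HF·pyridine (THF, 0 °C) would desilylate 12, and the freed hydroxyl would close on the formyl group to give (3R,4R)-3,4,5,7-tetramethyl-3,4-dihydro-1H-2-benzopyran-1,6,8-triol F4. Lactols react in Knoevenagel condensations through their open form or the derived iminium ion. Condensation of F4 with 19 under ethylenediammonium diacetate catalysis (MeCN, rt to 40 °C) should lead, through reversible oxa-Michael adducts of the side-chain hydroxyl, to irreversible lactonization and directly to 22, which makes step 11 unnecessary.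

**Step 8.** The strongly basic dianion may deprotonate ester 14 at its α-carbon instead of adding to it; β-elimination of the silyloxy group would follow and the conversion would be incomplete. The fallback sets out from 14 and returns at 17. It replaces the ester by a far more electrophilic aldehyde. Reduction of 14 with i-Bu2AlH (CH2Cl2, −78 °C) would give (3S)-3-[(tert-butyldimethylsilyl)oxy]butanal F5. Aldol addition of dianion 16 (THF, −78 °C) would give methyl (7S)-7-[(tert-butyldimethylsilyl)oxy]-5-hydroxy-3-oxooctanoate F6 as a mixture at C5. Oxidation of F6 with Dess–Martin periodinane (CH2Cl2, rt) would give 17.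

**Step 3.** During the quench, the amine released may add to the ynal in conjugate fashion, and base-induced propargyl–allenyl isomerization would scramble C4. The fallback sets out from lithium acetylide 4 and returns at 6. It reaches the aldehyde by oxidation under neutral conditions. Hydroxymethylation of 4 with paraformaldehyde (THF, −78 °C to rt) would give (4R,5R)-5-[(tert-butyldimethylsilyl)oxy]-4-methylhex-2-yn-1-ol F7. Oxidation of F7 with MnO2 (CH2Cl2, rt) would give 6.

## Further compounds

F1 | step 6 | (4R,5R)-5-[(tert-butyldimethylsilyl)oxy]-4-methylhex-2-ynenitrile | N#CC#C[C@@H](C)[C@@H](C)O[Si](C)(C)C(C)(C)C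
F2 | step 6 | 2-{(2R,3R)-3-[(tert-butyldimethylsilyl)oxy]butan-2-yl}-6-methoxy-3,5-dimethyl-4,6-bis[(trimethylsilyl)oxy]cyclohexa-1,4-diene-1-carbonitrile | COC1(O[Si](C)(C)C)C(C)=C(O[Si](C)(C)C)C(C)C([C@@H](C)[C@@H](C)O[Si](C)(C)C(C)(C)C)=C1C#N
F3 | step 6 | 6-{(2R,3R)-3-[(tert-butyldimethylsilyl)oxy]butan-2-yl}-2,4-dihydroxy-3,5-dimethylbenzonitrile | N#Cc1c(O)c(C)c(O)c(C)c1[C@@H](C)[C@@H](C)O[Si](C)(C)C(C)(C)C
F4 | step 10 | (3R,4R)-3,4,5,7-tetramethyl-3,4-dihydro-1H-2-benzopyran-1,6,8-triol (mixture at C1) | OC1O[C@H](C)[C@H](C)c2c(C)c(O)c(C)c(O)c12
F5 | step 8 | (3S)-3-[(tert-butyldimethylsilyl)oxy]butanal | C[C@H](O[Si](C)(C)C(C)(C)C)CC=O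
F6 | step 8 | methyl (7S)-7-[(tert-butyldimethylsilyl)oxy]-5-hydroxy-3-oxooctanoate (mixture at C5) | C[C@H](O[Si](C)(C)C(C)(C)C)CC(O)CC(=O)CC(=O)OC
F7 | step 3 | (4R,5R)-5-[(tert-butyldimethylsilyl)oxy]-4-methylhex-2-yn-1-ol | OCC#C[C@@H](C)[C@@H](C)O[Si](C)(C)C(C)(C)C
A1 | alternative 1 | 1-bromo-3,5-dimethoxy-2,4-dimethylbenzene | COc1cc(Br)c(C)c(OC)c1C
A2 | alternative 1 | (2R,3R)-3-(3,5-dimethoxy-2,4-dimethylphenyl)butan-2-ol | COc1cc([C@@H](C)[C@@H](C)O)c(C)c(OC)c1C
A3 | alternative 2 | 4-methyl-3-{(2R,3R)-3-[(tert-butyldimethylsilyl)oxy]butan-2-yl}cyclobut-2-en-1-one (mixture at C4) | CC1C(=O)C=C1[C@@H](C)[C@@H](C)O[Si](C)(C)C(C)(C)C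
A4 | alternative 2 | tri(propan-2-yl)(prop-1-yn-1-yloxy)silane | CC#CO[Si](C(C)C)(C(C)C)C(C)C
A5 | alternative 2 | 5-{(2R,3R)-3-[(tert-butyldimethylsilyl)oxy]butan-2-yl}-2,6-dimethyl-3-{[tri(propan-2-yl)silyl]oxy}phenol | Cc1c(O)c(C)c(O[Si](C(C)C)(C(C)C)C(C)C)cc1[C@@H](C)[C@@H](C)O[Si](C)(C)C(C)(C)C
A6 | alternative 3 | 5-{(2R,3R)-3-[(tert-butyldimethylsilyl)oxy]butan-2-yl}-7-[(tert-butyldimethylsilyl)oxy]-3-{1-methoxy-3-[(trimethylsilyl)oxy]buta-1,3-dien-1-yl}-6,8-dimethyl-2H-chromen-2-one (either alkene geometry) | Cc1c(O[Si](C)(C)C(C)(C)C)c(C)c2oc(=O)c(C(OC)=CC(=C)O[Si](C)(C)C)cc2c1[C@@H](C)[C@@H](C)O[Si](C)(C)C(C)(C)C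
A7 | alternative 3 | acetaldehyde | CC=O
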